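The route rests on cutting the upper pyran ring at O1–C2 and C4a–C4, which leaves unprotected resorcinol and an acyclic 1,3-diol (20) that already holds C2–C3–C4, the C3 aryl group (ring B, set by an Evans aldol) and the finished lower isoflavan. In one pot the primary carbinol C2 is bonded to a resorcinol oxygen and the benzylic carbinol C4 is ionised and captured by the ring carbon para to the remaining hydroxyl, a formal [3+3] annulation that closes ring C and sets C4 trans to C3. It exploits that C4 sits on C5' of ring B' (para to O2', ortho to OMe) and that C4a is ortho to O1 and para to O7 in symmetric ring A.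

Key step: step 13

Remark: the upper chroman is labelled O1, C2, C3, C4, C4a–C8a (ring A aromatic, ring C the pyran, ring B the C3 aryl group); the lower isoflavan carries rings A', C' and B' (C1' on its C3, O2', methoxy on C4', C5' bonded to the upper C4). Paeonol, 4-(benzyloxy)-2-hydroxybenzaldehyde, (4R)-4-benzyl-1,3-oxazolidin-2-one and resorcinol are taken as catalogue compounds.

Step 1
Reactants: 1 paeonol [1-(2-hydroxy-4-methoxyphenyl)ethan-1-one]
Product: 2 1-[2-(benzyloxy)-4-methoxyphenyl]ethan-1-one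
Conditions: BnBr, K2CO3, DMF, 60 °C
Reagents that add atoms: benzyl bromide, BrCc1ccccc1
Why: Williamson ether synthesis on the phenoxide (K2CO3 in DMF breaks the hydrogen bond to the ketone) masks the later O2' as a benzyl ether that lasts until the final hydrogenolysis; no stereocentre is involved.

Step 2
Reactants: 2 1-[2-(benzyloxy)-4-methoxyphenyl]ethan-1-one
Product: 4 [2-(benzyloxy)-4-methoxyphenyl]acetic acid, via thiomorpholide 3 (not isolated)
Conditions: S8, morpholine, 130 °C; then aq. NaOH, BnEt3NCl (cat.), 100 °C; then HCl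
Reagents that add atoms: sodium hydroxide, [Na+].[OH-]
Why: The Willgerodt–Kindler reaction moves the oxidised carbon to the chain end as thiomorpholide 3, and phase-transfer hydrolysis of the thioamide in the same flask should give the arylacetic acid, the benzyl aryl ether being inert to amine, sulfur and hydroxide.

Step 3
Reactants: 4 [2-(benzyloxy)-4-methoxyphenyl]acetic acid; 5 (4R)-4-benzyl-1,3-oxazolidin-2-one
Product: 7 (4R)-4-benzyl-3-{[2-(benzyloxy)-4-methoxyphenyl]acetyl}-1,3-oxazolidin-2-one, via mixed pivalic anhydride 6 (not isolated)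
Conditions: PivCl, Et3N, THF, −20 °C; then 5, LiCl, −20 °C to rt
Reagents that add atoms: none
Why: N-Acylation of the oxazolidinone through a mixed pivalic anhydride (LiCl/Et3N variant of the Evans imide synthesis) transfers the arylacetyl group because the hindered pivaloyl carbonyl is spared; the auxiliary stereocentre is not touched.

Step 4
Reactants: 7 (4R)-4-benzyl-3-{[2-(benzyloxy)-4-methoxyphenyl]acetyl}-1,3-oxazolidin-2-one
Product: 8 (4R)-4-benzyl-3-{[2-(benzyloxy)-5-bromo-4-methoxyphenyl]acetyl}-1,3-oxazolidin-2-one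
Conditions: NBS, MeCN, 0 °C, dark
Reagents that add atoms: N-bromosuccinimide, O=C1CCC(=O)N1Br
Why: Electrophilic aromatic bromination should go to the only unhindered carbon activated by both oxygens, para to the benzyloxy and ortho to the methoxy group, which is the later C5' of ring B'.

Step 5
Reactants: 9 4-(benzyloxy)-2-hydroxybenzaldehyde
Product: 10 4-(benzyloxy)-2-(methoxymethoxy)benzaldehyde
Conditions: MOMCl, iPr2NEt, CH2Cl2, 0 °C to rt
Reagents that add atoms: chloromethyl methyl ether, COCCl
Why: Base-mediated O-alkylation with MOMCl gives a phenol acetal that survives the boron aldol and the hydride reduction and is shed by acid in step 8.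

Step 6
Reactants: 8 (4R)-4-benzyl-3-{[2-(benzyloxy)-5-bromo-4-methoxyphenyl]acetyl}-1,3-oxazolidin-2-one; 10 4-(benzyloxy)-2-(methoxymethoxy)benzaldehyde
Product: 12 (4R)-4-benzyl-3-{(2R,3R)-3-[4-(benzyloxy)-2-(methoxymethoxy)phenyl]-2-[2-(benzyloxy)-5-bromo-4-methoxyphenyl]-3-hydroxypropanoyl}-1,3-oxazolidin-2-one, via boron enolate 11 (not isolated)
Conditions: Bu2BOTf, iPr2NEt, CH2Cl2, 0 °C; then 10, −78 to 0 °C; then pH 7 buffer, MeOH, H2O2, 0 °C
Reagents that add atoms: none
Why: Evans syn-aldol addition, in which the (Z)-boron enolate 11 reacts through a closed chair (Zimmerman–Traxler) transition state and the benzyl group of the (R)-auxiliary shields one enolate face, sets the α-carbon (the later C3 of the lower chroman) and the carbinol carbon (removed in step 8).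

Step 7
Reactants: 12 the syn-aldol imide of step 6
Product: 13 (1R,2S)-1-[4-(benzyloxy)-2-(methoxymethoxy)phenyl]-2-[2-(benzyloxy)-5-bromo-4-methoxyphenyl]propane-1,3-diol
Conditions: LiBH4, THF, H2O (1 equiv), 0 °C
Reagents that add atoms: none
Why: Reductive cleavage of the imide with LiBH4 attacks the exocyclic acyl carbonyl, frees auxiliary 5 for re-use and leaves the α-stereocentre untouched because no enolisation takes place.

Step 8
Reactants: 13 (1R,2S)-1-[4-(benzyloxy)-2-(methoxymethoxy)phenyl]-2-[2-(benzyloxy)-5-bromo-4-methoxyphenyl]propane-1,3-diol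
Product: 14 5-(benzyloxy)-2-{(2S)-2-[2-(benzyloxy)-5-bromo-4-methoxyphenyl]-3-hydroxypropyl}phenol
Conditions: Et3SiH, CF3CO2H, CH2Cl2, −20 °C to rt; then K2CO3, MeOH
Reagents that add atoms: none
Why: Ionic hydrogenation, in which acid ionises the 2,4-dioxygenated benzylic alcohol and Et3SiH should transfer hydride to the cation before it can lose a proton, runs alongside acid cleavage of the MOM acetal (its oxocarbenium ion is reduced as well), and methanolysis removes trifluoroacetate esters, so the stereocentre of step 6 is kept.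

Step 9
Reactants: 14 5-(benzyloxy)-2-{(2S)-2-[2-(benzyloxy)-5-bromo-4-methoxyphenyl]-3-hydroxypropyl}phenol
Product: 15 (3S)-7-(benzyloxy)-3-[2-(benzyloxy)-5-bromo-4-methoxyphenyl]-3,4-dihydro-2H-chromene
Conditions: PPh3, DIAD, THF, 0 °C to rt
Reagents that add atoms: none
Why: Intramolecular Mitsunobu etherification (6-exo-tet displacement at the primary carbon by the ortho phenol) closes pyran ring C' without touching the stereocentre.

Step 10
Reactants: 15 (3S)-7-(benzyloxy)-3-[2-(benzyloxy)-5-bromo-4-methoxyphenyl]-3,4-dihydro-2H-chromene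
Product: 17 4-(benzyloxy)-5-[(3S)-7-(benzyloxy)-3,4-dihydro-2H-chromen-3-yl]-2-methoxybenzaldehyde, via aryllithium 16 (not isolated)
Conditions: n-BuLi, THF, −78 °C; then DMF, −78 to 0 °C; aq. NH4Cl
Reagents that add atoms: N,N-dimethylformamide, CN(C)C=O
Why: Bromine–lithium exchange at −78 °C is faster than any deprotonation next to the ether oxygens, and aryllithium 16 is formylated by DMF (Bouveault-type formylation) exactly at C5'.

Step 11
Reactants: 7 (4R)-4-benzyl-3-{[2-(benzyloxy)-4-methoxyphenyl]acetyl}-1,3-oxazolidin-2-one; 17 4-(benzyloxy)-5-[(3S)-7-(benzyloxy)-3,4-dihydro-2H-chromen-3-yl]-2-methoxybenzaldehyde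
Product: 19 (4R)-4-benzyl-3-{(2R,3R)-3-{4-(benzyloxy)-5-[(3S)-7-(benzyloxy)-3,4-dihydro-2H-chromen-3-yl]-2-methoxyphenyl}-2-[2-(benzyloxy)-4-methoxyphenyl]-3-hydroxypropanoyl}-1,3-oxazolidin-2-one, via boron enolate 18 (not isolated)
Conditions: Bu2BOTf, iPr2NEt, CH2Cl2, 0 °C; then 17, −78 to 0 °C; then pH 7 buffer, MeOH, H2O2, 0 °C
Reagents that add atoms: none
Why: Second Evans syn-aldol addition with the same (R)-imide, in which the (Z)-boron enolate 18 adds to the aryl aldehyde through the closed chair transition state, lets the auxiliary fix the α-carbon as the later C3 of the upper chroman, while the carbinol configuration is of no consequence.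

Step 12
Reactants: 19 the syn-aldol imide of step 11
Product: 20 (1R,2S)-1-{4-(benzyloxy)-5-[(3S)-7-(benzyloxy)-3,4-dihydro-2H-chromen-3-yl]-2-methoxyphenyl}-2-[2-(benzyloxy)-4-methoxyphenyl]propane-1,3-diol
Conditions: LiBH4, THF, H2O (1 equiv), 0 °C
Reagents that add atoms: none
Why: LiBH4 reduction of the imide as in step 7 should give the 1,3-diol and return the auxiliary, the C3 stereocentre not being enolised under these conditions.

Step 13
Reactants: 20 the 1,3-diol of step 12; 21 resorcinol (benzene-1,3-diol)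
Product: 23 (3S,4R)-3-[2-(benzyloxy)-4-methoxyphenyl]-4-{4-(benzyloxy)-5-[(3S)-7-(benzyloxy)-3,4-dihydro-2H-chromen-3-yl]-2-methoxyphenyl}-3,4-dihydro-2H-chromen-7-ol, via aryl ether carbinol 22 (not isolated)
Conditions: 21 (3 equiv), PPh3, DIAD (1.2 equiv each), THF, 0 °C to rt; then solvent exchange to CH2Cl2–(CF3)2CHOH, CF3CO2H, −20 to 0 °C
Reagents that add atoms: none
Why: Mitsunobu activation turns the unhindered primary hydroxyl of 20 into an alkoxyphosphonium ion that is displaced by a resorcinol oxygen (O1–C2), and acid in the fluorinated alcohol then ionises the benzylic alcohol to a cation stabilised like a para-quinone methide by O2' and the ortho methoxy group of ring B', which is captured by the tethered ring carbon para to the free hydroxyl (C4a–C4). The closest known reaction types are the Mitsunobu aryl ether synthesis and the intramolecular Friedel–Crafts cycloalkylation of benzylic alcohols to 4-arylchromans. Ring C closes through a six-membered chair-like transition state, 6-exo-trig with respect to the quinone-methide-like C4=C5' unit, followed by re-aromatisation of ring A. C4 is the only new stereocentre and is controlled by C3: the cation holds C3–H in its plane (allylic 1,3-strain with the ortho methoxy group), the C3 aryl group sits equatorial and the tether can reach only the face anti to it, which should give the 3,4-trans (3S,4R) ring, while the carbinol configuration of 20 is erased on ionisation. The step needs primary over secondary hydroxyl selectivity (secured by the flanked, hindered benzylic carbinol), mono-alkylation of resorcinol (secured by the excess of the symmetric diphenol, whose two hydroxyls are equivalent), closure at the carbon para to the free hydroxyl and not at the one between the two oxygens (less hindered and para-activated), and intramolecular capture that outruns attack by free resorcinol or by the benzyloxy oxygen of ring B.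

Step 14
Reactants: 23 the tribenzyl ether of step 13
Product: 24 (3S,4R)-4-{4-hydroxy-5-[(3S)-7-hydroxy-3,4-dihydro-2H-chromen-3-yl]-2-methoxyphenyl}-3-(2-hydroxy-4-methoxyphenyl)-3,4-dihydro-2H-chromen-7-ol (CNP0152030.1)
Conditions: H2 (1 atm), 10% Pd/C, EtOAc–MeOH, rt
Reagents that add atoms: none
Why: Hydrogenolysis of the three benzyl aryl ethers over palladium on carbon frees the phenols of rings B, A' and B', while the alkyl aryl ethers, the methyl ethers and the diarylmethine C–C bonds are inert, so no stereocentre is touched.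

Compound list
1 | paeonol, 1-(2-hydroxy-4-methoxyphenyl)ethan-1-one | CC(=O)c1ccc(OC)cc1O | starting material
2 | 1-[2-(benzyloxy)-4-methoxyphenyl]ethan-1-one | CC(=O)c1ccc(OC)cc1OCc1ccccc1 | intermediate
3 | 2-[2-(benzyloxy)-4-methoxyphenyl]-1-(morpholin-4-yl)ethane-1-thione (not isolated) | COc1ccc(CC(=S)N2CCOCC2)c(OCc2ccccc2)c1 | intermediate
4 | [2-(benzyloxy)-4-methoxyphenyl]acetic acid | COc1ccc(CC(=O)O)c(OCc2ccccc2)c1 | intermediate
5 | (4R)-4-benzyl-1,3-oxazolidin-2-one | O=C1N[C@H](Cc2ccccc2)CO1 | starting material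
6 | [2-(benzyloxy)-4-methoxyphenyl]acetic pivalic anhydride (not isolated) | COc1ccc(CC(=O)OC(=O)C(C)(C)C)c(OCc2ccccc2)c1 | intermediate
7 | (4R)-4-benzyl-3-{[2-(benzyloxy)-4-methoxyphenyl]acetyl}-1,3-oxazolidin-2-one | COc1ccc(CC(=O)N2[C@H](Cc3ccccc3)COC2=O)c(OCc2ccccc2)c1 | intermediate
8 | (4R)-4-benzyl-3-{[2-(benzyloxy)-5-bromo-4-methoxyphenyl]acetyl}-1,3-oxazolidin-2-one | COc1cc(OCc2ccccc2)c(CC(=O)N2[C@H](Cc3ccccc3)COC2=O)cc1Br | intermediate
9 | 4-(benzyloxy)-2-hydroxybenzaldehyde | O=Cc1ccc(OCc2ccccc2)cc1O | starting material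
10 | 4-(benzyloxy)-2-(methoxymethoxy)benzaldehyde | O=Cc1ccc(OCc2ccccc2)cc1OCOC | intermediate
11 | (Z)-dibutylboron enolate of 8 (not isolated) | CCCCB(CCCC)O/C(=C\c1cc(Br)c(OC)cc1OCc1ccccc1)N1[C@H](Cc2ccccc2)COC1=O | intermediate
12 | (4R)-4-benzyl-3-{(2R,3R)-3-[4-(benzyloxy)-2-(methoxymethoxy)phenyl]-2-[2-(benzyloxy)-5-bromo-4-methoxyphenyl]-3-hydroxypropanoyl}-1,3-oxazolidin-2-one | O=C([C@H](c1cc(Br)c(OC)cc1OCc1ccccc1)[C@@H](O)c1ccc(OCc2ccccc2)cc1OCOC)N1[C@H](Cc2ccccc2)COC1=O | intermediate
13 | (1R,2S)-1-[4-(benzyloxy)-2-(methoxymethoxy)phenyl]-2-[2-(benzyloxy)-5-bromo-4-methoxyphenyl]propane-1,3-diol | OC[C@H](c1cc(Br)c(OC)cc1OCc1ccccc1)[C@@H](O)c1ccc(OCc2ccccc2)cc1OCOC | intermediate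
14 | 5-(benzyloxy)-2-{(2S)-2-[2-(benzyloxy)-5-bromo-4-methoxyphenyl]-3-hydroxypropyl}phenol | OC[C@H](c1cc(Br)c(OC)cc1OCc1ccccc1)Cc1ccc(OCc2ccccc2)cc1O | intermediate
15 | (3S)-7-(benzyloxy)-3-[2-(benzyloxy)-5-bromo-4-methoxyphenyl]-3,4-dihydro-2H-chromene | COc1cc(OCc2ccccc2)c([C@H]2COc3cc(OCc4ccccc4)ccc3C2)cc1Br | intermediate
16 | {4-(benzyloxy)-5-[(3S)-7-(benzyloxy)-3,4-dihydro-2H-chromen-3-yl]-2-methoxyphenyl}lithium (not isolated) | COc1cc(OCc2ccccc2)c([C@H]2COc3cc(OCc4ccccc4)ccc3C2)cc1[Li] | intermediate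
17 | 4-(benzyloxy)-5-[(3S)-7-(benzyloxy)-3,4-dihydro-2H-chromen-3-yl]-2-methoxybenzaldehyde | COc1cc(OCc2ccccc2)c([C@H]2COc3cc(OCc4ccccc4)ccc3C2)cc1C=O | intermediate
18 | (Z)-dibutylboron enolate of 7 (not isolated) | CCCCB(CCCC)O/C(=C\c1ccc(OC)cc1OCc1ccccc1)N1[C@H](Cc2ccccc2)COC1=O | intermediate
19 | (4R)-4-benzyl-3-{(2R,3R)-3-{4-(benzyloxy)-5-[(3S)-7-(benzyloxy)-3,4-dihydro-2H-chromen-3-yl]-2-methoxyphenyl}-2-[2-(benzyloxy)-4-methoxyphenyl]-3-hydroxypropanoyl}-1,3-oxazolidin-2-one | O=C([C@H](c1ccc(OC)cc1OCc1ccccc1)[C@@H](O)c1cc([C@H]2COc3cc(OCc4ccccc4)ccc3C2)c(OCc2ccccc2)cc1OC)N1[C@H](Cc2ccccc2)COC1=O | intermediate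
20 | (1R,2S)-1-{4-(benzyloxy)-5-[(3S)-7-(benzyloxy)-3,4-dihydro-2H-chromen-3-yl]-2-methoxyphenyl}-2-[2-(benzyloxy)-4-methoxyphenyl]propane-1,3-diol | OC[C@H](c1ccc(OC)cc1OCc1ccccc1)[C@@H](O)c1cc([C@H]2COc3cc(OCc4ccccc4)ccc3C2)c(OCc2ccccc2)cc1OC | intermediate
21 | resorcinol, benzene-1,3-diol | Oc1cccc(O)c1 | starting material
22 | (1R,2S)-1-{4-(benzyloxy)-5-[(3S)-7-(benzyloxy)-3,4-dihydro-2H-chromen-3-yl]-2-methoxyphenyl}-2-[2-(benzyloxy)-4-methoxyphenyl]-3-(3-hydroxyphenoxy)propan-1-ol (not isolated) | Oc1cccc(OC[C@H](c2ccc(OC)cc2OCc2ccccc2)[C@@H](O)c2cc([C@H]3COc4cc(OCc5ccccc5)ccc4C3)c(OCc3ccccc3)cc2OC)c1 | intermediate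
23 | (3S,4R)-3-[2-(benzyloxy)-4-methoxyphenyl]-4-{4-(benzyloxy)-5-[(3S)-7-(benzyloxy)-3,4-dihydro-2H-chromen-3-yl]-2-methoxyphenyl}-3,4-dihydro-2H-chromen-7-ol | COc1ccc([C@H]2COc3cc(O)ccc3[C@@H]2c2cc([C@H]3COc4cc(OCc5ccccc5)ccc4C3)c(OCc3ccccc3)cc2OC)c(OCc2ccccc2)c1 | intermediate
24 | (3S,4R)-4-{4-hydroxy-5-[(3S)-7-hydroxy-3,4-dihydro-2H-chromen-3-yl]-2-methoxyphenyl}-3-(2-hydroxy-4-methoxyphenyl)-3,4-dihydro-2H-chromen-7-ol | COc1ccc([C@H]2COc3cc(O)ccc3[C@@H]2c2cc([C@H]3COc4cc(O)ccc4C3)c(O)cc2OC)c(O)c1 | target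

Total step count: 14 steps. Longest linear sequence: 13 steps (steps 1–4 and 6–14); step 5 is the only side branch, and imide 7 is used twice (steps 4 and 11).

Steps most likely to fail

Step 13 (key step). In the Mitsunobu stage the electron-rich secondary benzylic hydroxyl may be activated as well (elimination towards the stilbene, ether formation at C4), and double alkylation of resorcinol may consume the diol. In the acid stage the cation may be intercepted by the neighbouring benzyloxy oxygen of ring B (five-membered ring closure with loss of benzyl) or may lose the C3 proton, which would erode the configuration at C3. The fallback reverses the order of bond formation and separates the two events; it sets out from 20 and comes back at 23. Diol 20 is stirred with excess resorcinol in (CF3)2CHOH–CH2Cl2 with catalytic p-toluenesulfonic acid at 0 °C, so that the C4a–C4 bond forms first by intermolecular Friedel–Crafts alkylation, anti to the C3 aryl group under acyclic control by allylic 1,3-strain. This should give the isolable (2S,3R)-2-[2-(benzyloxy)-4-methoxyphenyl]-3-{4-(benzyloxy)-5-[(3S)-7-(benzyloxy)-3,4-dihydro-2H-chromen-3-yl]-2-methoxyphenyl}-3-(2,4-dihydroxyphenyl)propan-1-ol F1. Intramolecular Mitsunobu etherification of F1 (PPh3, DIAD, THF; primary carbon and ortho phenol, as in step 9) then closes ring C and gives 23.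

Step 8. The benzylic cation lies next to the stereocentre: reversible proton loss to the stilbene followed by unselective reduction would erode the configuration at the lower C3. The benzyloxy oxygen of ring B' may also add to the cation (five-membered ring closure with loss of benzyl), or the acetal may be cleaved incompletely. The fallback avoids any cation by replacing aldol plus deoxygenation with an enolate alkylation; it sets out from 4 and 10 and comes back at 14. Aldehyde 10 is reduced with NaBH4 to [4-(benzyloxy)-2-(methoxymethoxy)phenyl]methanol F2, which CBr4/PPh3 converts into 4-(benzyloxy)-1-(bromomethyl)-2-(methoxymethoxy)benzene F3. Acid 4 is coupled as in step 3, through anhydride 6, with commercial (4S)-4-benzyl-1,3-oxazolidin-2-one to give (4S)-4-benzyl-3-{[2-(benzyloxy)-4-methoxyphenyl]acetyl}-1,3-oxazolidin-2-one F4, which is brominated as in step 4 to (4S)-4-benzyl-3-{[2-(benzyloxy)-5-bromo-4-methoxyphenyl]acetyl}-1,3-oxazolidin-2-one F5. The chelated sodium (Z)-enolate of F5 (NaHMDS, THF, −78 °C) is alkylated by F3 on the face opposite to the benzyl group. With the (S)-auxiliary this gives the same spatial arrangement at the α-carbon as the aldol with the (R)-auxiliary, namely (4S)-4-benzyl-3-{(2S)-3-[4-(benzyloxy)-2-(methoxymethoxy)phenyl]-2-[2-(benzyloxy)-5-bromo-4-methoxyphenyl]propanoyl}-1,3-oxazolidin-2-one F6. LiBH4 gives (2S)-3-[4-(benzyloxy)-2-(methoxymethoxy)phenyl]-2-[2-(benzyloxy)-5-bromo-4-methoxyphenyl]propan-1-ol F7, and HCl in MeOH removes the acetal to give 14.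

Step 2. At 130 °C sulfur may attack the benzylic CH2 of the benzyl ether or cause tar formation, and hydrolysis of the ortho-substituted thioamide may stall. The fallback uses an oxidative 1,2-aryl migration in place of the Willgerodt–Kindler reaction; it sets out from 2 and comes back at 4. Ketone 2 is treated with PhI(OAc)2 and catalytic H2SO4 in HC(OMe)3–MeOH, where the electron-rich aryl group migrates in the iodonium-activated enol ether, to give methyl [2-(benzyloxy)-4-methoxyphenyl]acetate F8. Saponification with LiOH in THF–H2O then gives 4.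

Further compounds
F1 | step 13 | (2S,3R)-2-[2-(benzyloxy)-4-methoxyphenyl]-3-{4-(benzyloxy)-5-[(3S)-7-(benzyloxy)-3,4-dihydro-2H-chromen-3-yl]-2-methoxyphenyl}-3-(2,4-dihydroxyphenyl)propan-1-ol | OC[C@H](c1ccc(OC)cc1OCc1ccccc1)[C@H](c1ccc(O)cc1O)c1cc([C@H]2COc3cc(OCc4ccccc4)ccc3C2)c(OCc2ccccc2)cc1OC
F2 | step 8 | [4-(benzyloxy)-2-(methoxymethoxy)phenyl]methanol | OCc1ccc(OCc2ccccc2)cc1OCOC
F3 | step 8 | 4-(benzyloxy)-1-(bromomethyl)-2-(methoxymethoxy)benzene | BrCc1ccc(OCc2ccccc2)cc1OCOC
F4 | step 8 | (4S)-4-benzyl-3-{[2-(benzyloxy)-4-methoxyphenyl]acetyl}-1,3-oxazolidin-2-one | COc1ccc(CC(=O)N2[C@@H](Cc3ccccc3)COC2=O)c(OCc2ccccc2)c1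
F5 | step 8 | (4S)-4-benzyl-3-{[2-(benzyloxy)-5-bromo-4-methoxyphenyl]acetyl}-1,3-oxazolidin-2-one | COc1cc(OCc2ccccc2)c(CC(=O)N2[C@@H](Cc3ccccc3)COC2=O)cc1Br
F6 | step 8 | (4S)-4-benzyl-3-{(2S)-3-[4-(benzyloxy)-2-(methoxymethoxy)phenyl]-2-[2-(benzyloxy)-5-bromo-4-methoxyphenyl]propanoyl}-1,3-oxazolidin-2-one | O=C([C@H](c1cc(Br)c(OC)cc1OCc1ccccc1)Cc1ccc(OCc2ccccc2)cc1OCOC)N1[C@@H](Cc2ccccc2)COC1=O
F7 | step 8 | (2S)-3-[4-(benzyloxy)-2-(methoxymethoxy)phenyl]-2-[2-(benzyloxy)-5-bromo-4-methoxyphenyl]propan-1-ol | OC[C@H](c1cc(Br)c(OC)cc1OCc1ccccc1)Cc1ccc(OCc2ccccc2)cc1OCOC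
F8 | step 2 | methyl [2-(benzyloxy)-4-methoxyphenyl]acetate | COC(=O)Cc1ccc(OC)cc1OCc1ccccc1
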